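Ring A is the hexasubstituted ring, its positions counted 1 to 6 (1 side chain, 2 OH, 3 aroyl, 4 OH, 5 butenyl, 6 OMe), and ring B is the 3-hydroxyphenyl ring; the side chain is C7 (ArCH2), C8 (stereocentre), C9 (isopropenyl carbon), C10–C11 (CH2CH2) and C12 (methallyl alkene carbon).
Retrosynthesis: the O–methyl bonds at positions 2 and 4 and the ring B O–isopropyl bond are cut first, then the bond from position 3 to the ketone carbon (aryllithium plus Weinreb amide) and the bond from position 5 to the alkenyl group (Negishi), then C9=CH2 and C9–CH3 so that C9 becomes an acyl carbon, and last C7–C8 and C10–C11 together.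
Enabling feature: with C9 at the acyl level, C10–C8–C9 is an acrylate and C8 lies between two CH2 groups, so C10 can accept a methallyl nucleophile and the enolate carbon C8 a ring A benzyl cation; the 2,4,6-trimethoxy pattern stabilises that cation and keeps positions 3 and 5 equivalent.
Forward: no ring is formed, since both arenes are bought; the chain is joined in one three-component step on the acryloyl imide, the auxiliary is exchanged for the isopropenyl group, ring A is substituted twice by ortho-lithiation (alkenyl, then aroyl), and the ketone directs removal of its two flanking methyl ethers.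
Stereochemistry: C8 (R) comes from the (S)-4-benzyloxazolidinone during the enolate benzylation; the E alkene comes from hydrozirconation–iodination and a stereoretentive coupling.

Key step: step 4

**Route**

Step 1
Reactants: 1 (S)-4-benzyloxazolidin-2-one; 2 acryloyl chloride
Product: 4 (S)-3-acryloyl-4-benzyloxazolidin-2-one, via bromomagnesium oxazolidinide 3 (not isolated)
Conditions: MeMgBr, THF, 0 °C; then 2, −78 → 0 °C
Reagents that add atoms: none
Why: N-acylation of the magnesium salt of an oxazolidinone with an acid chloride is the standard imide synthesis, and the magnesium counter-ion at low temperature suppresses anionic polymerisation of the acrylate.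

Step 2
Reactants: 5 2,4,6-trimethoxybenzaldehyde
Product: 6 2,4,6-trimethoxybenzyl alcohol
Conditions: NaBH4, MeOH, 0 °C
Reagents that add atoms: none
Why: Borohydride reduction of an aryl aldehyde to the benzylic alcohol is fast and clean under basic conditions, which the acid-labile electron-rich benzyl alcohol requires.

Step 3
Reactants: 6 2,4,6-trimethoxybenzyl alcohol
Product: 7 2,4,6-trimethoxybenzyl acetate
Conditions: Ac2O, Et3N, DMAP (cat.), CH2Cl2, 0 °C; NaHCO3 work-up, used without chromatography
Reagents that add atoms: acetic anhydride, CC(=O)OC(C)=O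
Why: DMAP-catalysed O-acetylation proceeds under basic conditions, so the readily ionised benzylic ester should survive to be used fresh.

Step 4
Reactants: 4 (S)-3-acryloyl-4-benzyloxazolidin-2-one; 7 2,4,6-trimethoxybenzyl acetate; 8 methallyltrimethylsilane
Product: 10 (S)-4-benzyl-3-[(2R)-5-methyl-2-(2,4,6-trimethoxybenzyl)hex-5-enoyl]oxazolidin-2-one, via chlorotitanium Z-enolate 9 (not isolated)
Conditions: 4, TiCl4 (1.1 equiv), CH2Cl2, −78 °C; 8 (0.95 equiv), −78 → −40 °C; then 7 (1.1 equiv) added slowly, −78 → −20 °C; aq. NaHCO3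
Reagents that add atoms: none
Why: Proposed new method: TiCl4 binds both imide carbonyls of 4 and holds the acryloyl unit s-cis, the allylsilane 8 attacks the β-carbon (C10–C11) and chloride-assisted loss of Me3SiCl from the β-silyl cation leaves the chelated Z trichlorotitanium enolate 9, whose carbon C8 then captures the 2,4,6-trimethoxybenzyl cation that the Lewis-acidic medium releases from acetate 7 (C7–C8). The closest known reaction types are the TiCl4-mediated Hosomi–Sakurai conjugate allylation of N-enoyl oxazolidinones with aldehyde trapping of the titanium enolate and the SN1-type alkylation of chlorotitanium imide enolates with cation-forming electrophiles; what is untested is their union with a benzylic acetate in one flask. No ring is closed. The new stereocentre C8 is controlled by the (S)-benzyl group of the auxiliary, which shields one face of the chelated Z-enolate so that the cation enters from the opposite face and gives the 2R imide. The step needs conjugate rather than carbonyl addition (secured by the unsubstituted β-carbon and two-point activation of the imide), capture of the cation by the enolate rather than by allylsilane or by another arene (secured by making 8 the limiting reagent and adding 7 slowly at −78 °C) and survival of the new 1,1-disubstituted alkene (secured by low temperature and a basic quench).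

Step 5
Reactants: 10 (S)-4-benzyl-3-[(2R)-5-methyl-2-(2,4,6-trimethoxybenzyl)hex-5-enoyl]oxazolidin-2-one
Product: 11 S-ethyl (2R)-5-methyl-2-(2,4,6-trimethoxybenzyl)hex-5-enethioate
Conditions: EtSH, n-BuLi, THF, 0 °C
Reagents that add atoms: ethanethiol (used as LiSEt), CCS
Why: Thiolate transacylation of an N-acyl oxazolidinone should work because the small, weakly basic LiSEt attacks the exocyclic carbonyl even of a hindered α-branched imide, releasing the auxiliary without touching C8.

Step 6
Reactants: 11 S-ethyl (2R)-5-methyl-2-(2,4,6-trimethoxybenzyl)hex-5-enethioate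
Product: 12 (3R)-6-methyl-3-(2,4,6-trimethoxybenzyl)hept-6-en-2-one
Conditions: Me2CuLi (from MeLi and CuI), Et2O, −78 → −40 °C
Reagents that add atoms: Me2CuLi (from MeLi and CuI), [Li+].C[Cu-]C
Why: Ketone synthesis from a thioester and lithium dimethylcuprate Me2CuLi replaces the thiolate once and does not add to the resulting ketone at low temperature, so the α-stereocentre is not exposed to a strong base.

Step 7
Reactants: 12 (3R)-6-methyl-3-(2,4,6-trimethoxybenzyl)hept-6-en-2-one
Product: 13 1,3,5-trimethoxy-2-[(2R)-5-methyl-2-(prop-1-en-2-yl)hex-5-en-1-yl]benzene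
Conditions: Cp2TiMe2, toluene, 65 °C, dark
Reagents that add atoms: Cp2TiMe2, C[Ti](C)(C1C=CC=C1)C1C=CC=C1
Why: Petasis methylenation with the methylidene Cp2Ti=CH2 formed thermally from Cp2TiMe2 converts the methyl ketone into the isopropenyl group under non-basic conditions, which avoids enolisation at C8.

Step 8
Reactants: 14 3-methylbut-1-yne
Product: 16 (E)-1-iodo-3-methylbut-1-ene, via alkenylzirconocene chloride 15 (not isolated)
Conditions: Cp2Zr(H)Cl, CH2Cl2, rt; then iodine, 0 °C
Reagents that add atoms: iodine, [I][I]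
Why: Hydrozirconation adds Zr–H syn across the terminal alkyne with zirconium at the terminal carbon and iodinolysis occurs with retention, so only the E alkenyl iodide should form.

Step 9
Reactants: 13 1,3,5-trimethoxy-2-[(2R)-5-methyl-2-(prop-1-en-2-yl)hex-5-en-1-yl]benzene; 16 (E)-1-iodo-3-methylbut-1-ene
Product: 19 1,3,5-trimethoxy-2-[(2R)-5-methyl-2-(prop-1-en-2-yl)hex-5-en-1-yl]-4-[(E)-3-methylbut-1-en-1-yl]benzene, via aryllithium 17 (not isolated), via arylzinc chloride 18 (not isolated)
Conditions: n-BuLi (1.05 equiv), THF, 0 °C; ZnCl2, 0 °C → rt; 16, Pd2(dba)3 (2 mol %), SPhos (8 mol %), THF, 50 °C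
Reagents that add atoms: none
Why: Directed ortho-metalation between two methoxy groups (the two free ring A positions are equivalent and one equivalent of base gives the mono-anion), transmetalation to zinc and Negishi coupling with the alkenyl iodide should install the butenyl group with retention of the E geometry.

Step 10
Reactants: 20 methyl 3-hydroxybenzoate
Product: 21 methyl 3-isopropoxybenzoate
Conditions: 2-bromopropane, K2CO3, DMF, 60 °C
Reagents that add atoms: 2-bromopropane, CC(C)Br
Why: Williamson etherification of a phenol with a secondary bromide under K2CO3 in DMF is routine and gives an ether that tolerates organolithium reagents and is later cleaved by BCl3.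

Step 11
Reactants: 21 methyl 3-isopropoxybenzoate
Product: 22 N-methoxy-N-methyl-3-isopropoxybenzamide
Conditions: MeNHOMe·HCl, i-PrMgCl, THF, −20 → 0 °C
Reagents that add atoms: N,O-dimethylhydroxylamine hydrochloride, CNOC.Cl
Why: Direct aminolysis of an ester by the chloromagnesium amide of N,O-dimethylhydroxylamine is a standard one-step route to Weinreb amides.

Step 12
Reactants: 19 1,3,5-trimethoxy-2-[(2R)-5-methyl-2-(prop-1-en-2-yl)hex-5-en-1-yl]-4-[(E)-3-methylbut-1-en-1-yl]benzene; 22 N-methoxy-N-methyl-3-isopropoxybenzamide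
Product: 24 (3-isopropoxyphenyl)[2,4,6-trimethoxy-3-[(2R)-5-methyl-2-(prop-1-en-2-yl)hex-5-en-1-yl]-5-[(E)-3-methylbut-1-en-1-yl]phenyl]methanone, via aryllithium 23 (not isolated)
Conditions: n-BuLi (1.05 equiv), THF, 0 °C; then 22, −78 → 0 °C; aq. NH4Cl
Reagents that add atoms: none
Why: The last ring A hydrogen lies between two methoxy groups and should be removed by directed ortho-metalation, and the aryllithium adds to the Weinreb amide to give a chelated tetrahedral adduct that releases the diaryl ketone only on work-up (Weinreb ketone synthesis).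

Step 13
Reactants: 24 (3-isopropoxyphenyl)[2,4,6-trimethoxy-3-[(2R)-5-methyl-2-(prop-1-en-2-yl)hex-5-en-1-yl]-5-[(E)-3-methylbut-1-en-1-yl]phenyl]methanone
Product: 25 (3-hydroxyphenyl)[2,6-dihydroxy-4-methoxy-3-[(2R)-5-methyl-2-(prop-1-en-2-yl)hex-5-en-1-yl]-5-[(E)-3-methylbut-1-en-1-yl]phenyl]methanone (CNP0208548.1)
Conditions: BCl3 (6 equiv), 2,6-di-tert-butyl-4-methylpyridine, CH2Cl2, −78 → 0 °C; inverse quench into cold aq. NaHCO3
Reagents that add atoms: none
Why: Chelation-directed ether cleavage should work because BCl3 bound to the ketone oxygen activates in turn the two flanking methoxy groups toward chloride attack while the unchelated methoxy group at position 6 of ring A, para to the ketone, is spared, the ring B isopropyl ether is cleaved by BCl3 as secondary alkyl aryl ethers are, and the hindered pyridine scavenges adventitious HCl to protect the alkenes.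

**Compound list**

1 | (S)-4-benzyloxazolidin-2-one | O=C1N[C@@H](Cc2ccccc2)CO1 | starting material
2 | acryloyl chloride | C=CC(=O)Cl | starting material
3 | bromomagnesium salt of (S)-4-benzyloxazolidin-2-one (not isolated) | O=C1N([Mg]Br)[C@@H](Cc2ccccc2)CO1 | intermediate
4 | (S)-3-acryloyl-4-benzyloxazolidin-2-one | C=CC(=O)N1C(=O)OC[C@@H]1Cc1ccccc1 | intermediate
5 | 2,4,6-trimethoxybenzaldehyde | COc1cc(OC)c(C=O)c(OC)c1 | starting material
6 | 2,4,6-trimethoxybenzyl alcohol | COc1cc(OC)c(CO)c(OC)c1 | intermediate
7 | 2,4,6-trimethoxybenzyl acetate | CC(=O)OCc1c(OC)cc(OC)cc1OC | intermediate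
8 | methallyltrimethylsilane | C=C(C)C[Si](C)(C)C | starting material
9 | trichlorotitanium Z-enolate of (S)-4-benzyl-3-(5-methylhex-5-enoyl)oxazolidin-2-one (not isolated) | C=C(C)CC/C=C(\O[Ti](Cl)(Cl)Cl)N1C(=O)OC[C@@H]1Cc1ccccc1 | intermediate
10 | (S)-4-benzyl-3-[(2R)-5-methyl-2-(2,4,6-trimethoxybenzyl)hex-5-enoyl]oxazolidin-2-one | C=C(C)CC[C@H](Cc1c(OC)cc(OC)cc1OC)C(=O)N1C(=O)OC[C@@H]1Cc1ccccc1 | intermediate
11 | S-ethyl (2R)-5-methyl-2-(2,4,6-trimethoxybenzyl)hex-5-enethioate | C=C(C)CC[C@H](Cc1c(OC)cc(OC)cc1OC)C(=O)SCC | intermediate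
12 | (3R)-6-methyl-3-(2,4,6-trimethoxybenzyl)hept-6-en-2-one | C=C(C)CC[C@H](Cc1c(OC)cc(OC)cc1OC)C(C)=O | intermediate
13 | 1,3,5-trimethoxy-2-[(2R)-5-methyl-2-(prop-1-en-2-yl)hex-5-en-1-yl]benzene | C=C(C)CC[C@H](Cc1c(OC)cc(OC)cc1OC)C(=C)C | intermediate
14 | 3-methylbut-1-yne | CC(C)C#C | starting material
15 | chlorobis(cyclopentadienyl)[(E)-3-methylbut-1-en-1-yl]zirconium (not isolated) | CC(C)/C=C/[Zr](Cl)(C1C=CC=C1)C1C=CC=C1 | intermediate
16 | (E)-1-iodo-3-methylbut-1-ene | CC(C)/C=C/I | intermediate
17 | aryllithium of 13, lithium at the ring A position between two methoxy groups (not isolated) | C=C(C)CC[C@H](Cc1c(OC)cc(OC)c([Li])c1OC)C(=C)C | intermediate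
18 | arylzinc chloride from 17 (not isolated) | C=C(C)CC[C@H](Cc1c(OC)cc(OC)c([Zn]Cl)c1OC)C(=C)C | intermediate
19 | 1,3,5-trimethoxy-2-[(2R)-5-methyl-2-(prop-1-en-2-yl)hex-5-en-1-yl]-4-[(E)-3-methylbut-1-en-1-yl]benzene | C=C(C)CC[C@H](Cc1c(OC)cc(OC)c(/C=C/C(C)C)c1OC)C(=C)C | intermediate
20 | methyl 3-hydroxybenzoate | COC(=O)c1cccc(O)c1 | starting material
21 | methyl 3-isopropoxybenzoate | COC(=O)c1cccc(OC(C)C)c1 | intermediate
22 | N-methoxy-N-methyl-3-isopropoxybenzamide | CON(C)C(=O)c1cccc(OC(C)C)c1 | intermediate
23 | aryllithium of 19, lithium at the last free ring A position (not isolated) | C=C(C)CC[C@H](Cc1c(OC)c([Li])c(OC)c(/C=C/C(C)C)c1OC)C(=C)C | intermediate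
24 | (3-isopropoxyphenyl)[2,4,6-trimethoxy-3-[(2R)-5-methyl-2-(prop-1-en-2-yl)hex-5-en-1-yl]-5-[(E)-3-methylbut-1-en-1-yl]phenyl]methanone | C=C(C)CC[C@H](Cc1c(OC)c(C(=O)c2cccc(OC(C)C)c2)c(OC)c(/C=C/C(C)C)c1OC)C(=C)C | intermediate
25 | (3-hydroxyphenyl)[2,6-dihydroxy-4-methoxy-3-[(2R)-5-methyl-2-(prop-1-en-2-yl)hex-5-en-1-yl]-5-[(E)-3-methylbut-1-en-1-yl]phenyl]methanone (CNP0208548.1) | C=C(C)CC[C@H](Cc1c(O)c(C(=O)c2cccc(O)c2)c(O)c(/C=C/C(C)C)c1OC)C(=C)C | target

**Step count**

Total: 13 steps. Longest linear sequence: 9 steps (steps 2, 3, 4, 5, 6, 7, 9, 12, 13, from 2,4,6-trimethoxybenzaldehyde).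

**Steps most likely to fail**

Step 4 (proposed new method). The two stages may interfere with each other: the benzyl cation may be intercepted by residual allylsilane or by a second electron-rich arene (oligomerisation), the enolate may be protonated before it is alkylated, and facial control may erode if Me3SiCl silylates the enolate so that it reacts in an open, non-chelated form. The fallback makes the two bonds in two known operations and sets out from 4 and 8. TiCl4-mediated Hosomi–Sakurai addition in CH2Cl2 at −78 °C with an aqueous quench should give (S)-4-benzyl-3-(5-methylhex-5-enoyl)oxazolidin-2-one F1, which is purified. F1 is then enolised with TiCl4 and i-Pr2NEt in CH2Cl2 at 0 °C to the same chelated enolate 9, now free of silane and Me3SiCl. This enolate is alkylated with acetate 7 at −78 → 0 °C (SN1-type alkylation of a chlorotitanium imide enolate under auxiliary control), and the route is rejoined at 10.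

Step 13. The second ortho-demethylation may stall at the boron chelate of the mono-phenol, and forcing it risks proton-induced cyclisation of the isopropenyl group onto the freed phenol at position 2 of ring A or loss of the methyl ether at position 6. The fallback uses an aprotic magnesium chelate with iodide as the nucleophile and a ring B silyl ether that needs no Lewis acid; it sets out from 19 and 20 and comes back at 25. Ester 20 is silylated (TBSCl, imidazole, DMF) to methyl 3-(tert-butyldimethylsilyloxy)benzoate F2, which is converted (MeNHOMe·HCl, i-PrMgCl, THF) into 3-(tert-butyldimethylsilyloxy)-N-methoxy-N-methylbenzamide F3. Aryllithium 23, made from 19 as in step 12, is acylated with F3 to give [3-(tert-butyldimethylsilyloxy)phenyl][2,4,6-trimethoxy-3-[(2R)-5-methyl-2-(prop-1-en-2-yl)hex-5-en-1-yl]-5-[(E)-3-methylbut-1-en-1-yl]phenyl]methanone F4. MgI2·OEt2 in toluene at 70 °C then removes the two methyl ethers ortho to the ketone, forming MeI and no protic acid, so the mixture can be heated until the second cleavage is complete; this should give [3-(tert-butyldimethylsilyloxy)phenyl][2,6-dihydroxy-4-methoxy-3-[(2R)-5-methyl-2-(prop-1-en-2-yl)hex-5-en-1-yl]-5-[(E)-3-methylbut-1-en-1-yl]phenyl]methanone F5. Finally n-Bu4NF buffered with AcOH in THF at 0 °C removes the silyl ether to reach 25.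

Step 12. n-BuLi may add to the styrene-type double bond, or metalation may occur at a site other than the ring C–H. The fallback introduces the aroyl group before the alkene exists; it sets out from 13 and comes back at 24. Aryllithium 17 (n-BuLi, THF, 0 °C) is acylated with Weinreb amide 22 to give (3-isopropoxyphenyl)[2,4,6-trimethoxy-3-[(2R)-5-methyl-2-(prop-1-en-2-yl)hex-5-en-1-yl]phenyl]methanone F6. The one remaining, still strongly activated ring A position is brominated with NBS in MeCN at −20 °C to give [3-bromo-2,4,6-trimethoxy-5-[(2R)-5-methyl-2-(prop-1-en-2-yl)hex-5-en-1-yl]phenyl](3-isopropoxyphenyl)methanone F7. Negishi coupling of F7 with (E)-(3-methylbut-1-en-1-yl)zinc chloride F8, made from alkenylzirconocene 15 and ZnCl2 (Pd2(dba)3, SPhos, THF, 50 °C), then installs the E-butenyl group and gives 24.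

**Further compounds**

F1 | step 4 | (S)-4-benzyl-3-(5-methylhex-5-enoyl)oxazolidin-2-one | C=C(C)CCCC(=O)N1C(=O)OC[C@@H]1Cc1ccccc1
F2 | step 13 | methyl 3-(tert-butyldimethylsilyloxy)benzoate | COC(=O)c1cccc(O[Si](C)(C)C(C)(C)C)c1
F3 | step 13 | 3-(tert-butyldimethylsilyloxy)-N-methoxy-N-methylbenzamide | CON(C)C(=O)c1cccc(O[Si](C)(C)C(C)(C)C)c1
F4 | step 13 | [3-(tert-butyldimethylsilyloxy)phenyl][2,4,6-trimethoxy-3-[(2R)-5-methyl-2-(prop-1-en-2-yl)hex-5-en-1-yl]-5-[(E)-3-methylbut-1-en-1-yl]phenyl]methanone | C=C(C)CC[C@H](Cc1c(OC)c(C(=O)c2cccc(O[Si](C)(C)C(C)(C)C)c2)c(OC)c(/C=C/C(C)C)c1OC)C(=C)C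
F5 | step 13 | [3-(tert-butyldimethylsilyloxy)phenyl][2,6-dihydroxy-4-methoxy-3-[(2R)-5-methyl-2-(prop-1-en-2-yl)hex-5-en-1-yl]-5-[(E)-3-methylbut-1-en-1-yl]phenyl]methanone | C=C(C)CC[C@H](Cc1c(O)c(C(=O)c2cccc(O[Si](C)(C)C(C)(C)C)c2)c(O)c(/C=C/C(C)C)c1OC)C(=C)C
F6 | step 12 | (3-isopropoxyphenyl)[2,4,6-trimethoxy-3-[(2R)-5-methyl-2-(prop-1-en-2-yl)hex-5-en-1-yl]phenyl]methanone | C=C(C)CC[C@H](Cc1c(OC)c(C(=O)c2cccc(OC(C)C)c2)c(OC)cc1OC)C(=C)C
F7 | step 12 | [3-bromo-2,4,6-trimethoxy-5-[(2R)-5-methyl-2-(prop-1-en-2-yl)hex-5-en-1-yl]phenyl](3-isopropoxyphenyl)methanone | C=C(C)CC[C@H](Cc1c(OC)c(C(=O)c2cccc(OC(C)C)c2)c(OC)c(Br)c1OC)C(=C)C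
F8 | step 12 | (E)-(3-methylbut-1-en-1-yl)zinc chloride | CC(C)/C=C/[Zn]Cl
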